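**Retrosynthetic overview**
- Atom labels: ring D = C1(CO2CH3)–C2–C3(OH)(CH3)–C4(=O)–C5(CH3)–C18(spiro-oxirane); ring C = C1–C18–C5–C6–C7–C17; ring B = C7–C8(CH3)=C9–C14=C15–C16–C17(CH3); ring A = C9–C10–C11(=O)–O12–C13(CH3)2–C14.
- Feature and key disconnection: the adjacent ring-fusion atoms of rings B and C, quaternary C17 (CH3) and C7 (H), lie β and α to C8 once C8 is a cycloheptenone carbonyl. C17–CH3 and C7–C6 are therefore cut together (copper-catalysed asymmetric methyl conjugate addition, then enolate alkylation), and ring B is bought as cycloheptane-1,3-dione and never closed.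
- Ring C: C1–C18 by Dieckmann condensation between the acetate arm on C17 and the propanoate arm on C7. Ring D: C1–C2 and C4–C5 by Michael/aldol annulation with methacrolein, then C18=O to C18=CH2 and hydroxylation at C3.
- Ring A last: C8 ketone to C9=C14 enone, iodide on C9, CH3 onto C8 with 1,3-carbonyl transposition to C14, acetate arm on C9 (C9–C10), acetyl on C14 through the dienyl triflate (C14–C13), CH3MgBr and lactonisation (O12–C11).
- Ring order: B (bought), C, D, A, then the oxirane by C3–OH-directed epoxidation of C18=CH2.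

Key step: step 3

Remark: a 2-silyloxyethyl-lithium would collapse by β-elimination, so the two-carbon C1 arm on C17 is carried as an allyl group whose terminal carbon is excised in step 6; centres that form as mixtures and are erased later (C5 in 12–15 and 17, C1 in 15, C3/C4 in 17–22, C8 in 29) are left undefined in the SMILES.

Step 1
Reactants: 1 cycloheptane-1,3-dione
Product: 2 3-ethoxycyclohept-2-en-1-one
Conditions: EtOH, TsOH·H2O (cat.), PhMe, reflux, Dean–Stark
Reagents that add atoms: ethanol, CCO
Why: Acid-catalysed enol ether formation from the symmetrical cyclic 1,3-dione with azeotropic removal of water should give the vinylogous ester, and symmetry removes any regiochemical question.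

Step 2
Reactants: 2 3-ethoxycyclohept-2-en-1-one; 3 prop-2-en-1-ylmagnesium bromide
Product: 6 3-(prop-2-en-1-yl)cyclohept-2-en-1-one, via magnesium alkoxide 4 (not isolated), via hydroxy ketone 5 (not isolated)
Conditions: THF, 0 °C; then 1 M HCl, MeCN, 23 °C
Reagents that add atoms: water, O
Why: Stork–Danheiser transposition, in which the Grignard reagent adds 1,2 to the vinylogous ester and dilute acid then hydrolyses the enol ether and dehydrates the β-hydroxy ketone, should give the 3-substituted enone, acid being chosen because seven-membered β-hydroxy ketones ring-contract by retro-aldol under base.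

Step 3
Reactants: 6 3-(prop-2-en-1-yl)cyclohept-2-en-1-one; 7 trimethylaluminium; 8 methyl 2-(bromomethyl)prop-2-enoate
Product: 10 methyl 2-{[(1R,2R)-2-methyl-7-oxo-2-(prop-2-en-1-yl)cycloheptyl]methyl}prop-2-enoate, via dimethylaluminium enolate 9 (not isolated)
Conditions: copper thiophene-2-carboxylate CuO2CC4H3S (2 mol %), phosphoramidite L* = O,O′-(biphenyl-2,2′-diyl) N,N-bis[1-(2-naphthyl)ethyl]phosphoramidite, the enantiomer that gives (R) at C17 (4 mol %), Al(CH3)3 (1.4 equiv), Et2O, −30 °C; then CH3Li (1.4 equiv), THF, −78 °C; then 8 (2 equiv), −78 → 0 °C; minor C7 epimer recycled with DBU, PhMe, 23 °C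
Reagents that add atoms: none
Why: A chiral methylcopper species (monovalent copper bound to the phosphoramidite), formed by transmetalation from Al(CH3)3, should add methyl to C17 through a π-complex and a trivalent copper σ-intermediate and leave the regiodefined C7=C8 dimethylaluminium enolate 9. CH3Li converts 9 into the more nucleophilic aluminate enolate, which attacks the CH2 terminus of bromide 8 by addition–elimination (SN2′) and so forms C6–C7. The closest known reaction type is the copper-catalysed asymmetric conjugate addition of trialkylaluminium reagents to 3-substituted cyclic enones with trapping of the metal enolate by an allylic halide. No ring is closed, since ring B is the purchased seven-membered ring. C17 is set by the ligand, and C7 by approach of the electrophile anti to the larger allyl arm, a preference expected to be modest and therefore backed by base equilibration at C7 (α to the C8 ketone) with separation and recycling of the cis epimer. The step needs 1,4- over 1,2-addition and C-alkylation at the more hindered α-carbon, which the soft methylcopper reagent, the enolate double bond fixed between C7 and C8, and the SN2′-reactive bromide should secure.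

Step 4
Reactants: 10 methyl 2-{[(1R,2R)-2-methyl-7-oxo-2-(prop-2-en-1-yl)cycloheptyl]methyl}prop-2-enoate
Product: 12 methyl 2-methyl-3-[(1R,2R)-2-methyl-7-oxo-2-(prop-2-en-1-yl)cycloheptyl]propanoate, via silyl ketene acetal 11 (not isolated)
Conditions: [(Ph3P)CuH]6 (5 mol %), PhMe2SiH (1.5 equiv), PhMe, 23 °C; then 1 M HCl, THF
Reagents that add atoms: none
Why: Copper hydride conjugate reduction should touch only the electron-poor 1,1-disubstituted acrylate (the ketone and the isolated alkene are inert to the triphenylphosphine-bound hydride), and the silyl ketene acetal is hydrolysed on work-up, the new C5 centre forming as a mixture that is erased when C5 becomes a bridgehead.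

Step 5
Reactants: 12 methyl 2-methyl-3-[(1R,2R)-2-methyl-7-oxo-2-(prop-2-en-1-yl)cycloheptyl]propanoate
Product: 13 methyl 2-methyl-3-[(6R,7R)-7-methyl-7-(prop-2-en-1-yl)-1,4-dioxaspiro[4.6]undecan-6-yl]propanoate
Conditions: (Me3SiOCH2)2, Me3SiOTf (cat.), CH2Cl2, −78 → −20 °C
Reagents that add atoms: 1,2-bis(trimethylsilyloxy)ethane, C[Si](C)(C)OCCO[Si](C)(C)C
Why: Silyl-triflate-catalysed ketalisation with the bis-silyl glycol ether should protect even this α-branched ketone at low temperature, which is needed because the C8 ketone enolate would otherwise attack either ester in six-membered Claisen closures during step 7.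

Step 6
Reactants: 13 methyl 2-methyl-3-[(6R,7R)-7-methyl-7-(prop-2-en-1-yl)-1,4-dioxaspiro[4.6]undecan-6-yl]propanoate
Product: 14 methyl 3-[(6R,7R)-7-(2-methoxy-2-oxoethyl)-7-methyl-1,4-dioxaspiro[4.6]undecan-6-yl]-2-methylpropanoate
Conditions: O3, NaOH (2.5 M in MeOH), CH2Cl2, −78 °C
Reagents that add atoms: ozone, [O-][O+]=O; methanol, CO
Why: Ozonolysis in methanolic NaOH should convert the terminal alkene directly into the methyl ester through the α-methoxy hydroperoxide, which base fragments to the ester, so that the allyl group becomes the C1 acetate arm with loss of its terminal carbon.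

Step 7
Reactants: 14 methyl 3-[(6R,7R)-7-(2-methoxy-2-oxoethyl)-7-methyl-1,4-dioxaspiro[4.6]undecan-6-yl]-2-methylpropanoate
Product: 15 ring B/C β-keto ester (C1–CO2CH3; C18 ketone; C5–CH3; C8 dioxolane; trans B/C fusion)
Conditions: KOt-Bu (2.5 equiv), THF, 0 → 23 °C; then AcOH
Reagents that add atoms: none
Why: Dieckmann condensation under equilibrating conditions should give the six-membered β-keto ester formed through the C1–C18 bond, because only that regioisomer is held as a stabilised enolate, whereas closure of C5 onto the other ester gives a non-enolisable β-keto ester that reverts.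

Step 8
Reactants: 15 ring B/C β-keto ester; 16 methacrolein
Product: 18 ring D aldol product (bicyclo[3.3.1]nonane; C4–OH; C18 ketone; C8 dioxolane), via Michael adduct 17 (not isolated)
Conditions: 16 (1.5 equiv), DBU (0.5 equiv), MeCN, 0 → 50 °C
Reagents that add atoms: none
Why: Base-catalysed Michael addition of the β-keto ester to the enal followed by intramolecular aldol addition of the C18 ketone (through its C5 enol) to the aldehyde, a known domino annulation of cyclic β-keto esters to bicyclo[3.3.1]nonanes, should close ring D, with C1 set by axial attack anti to the axial C17 methyl, C5 then forced by the bridge, and C3/C4 formed as mixtures that are erased later.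

Step 9
Reactants: 18 ring D aldol product
Product: 19 C4 acetate of 18
Conditions: Ac2O, DMAP, pyridine, 23 °C
Reagents that add atoms: acetic anhydride, CC(=O)OC(C)=O
Why: DMAP-catalysed acylation should cap the secondary alcohol with a small group that keeps it away from the titanium reagent and blocks retro-aldol cleavage, elimination being impossible at the bridgehead.

Step 10
Reactants: 19 C4 acetate of 18
Product: 20 C18-methylene acetate
Conditions: Zn, CH2Br2, TiCl4, THF, 0 °C; then 19, CH2Cl2, 23 °C
Reagents that add atoms: dibromomethane, BrCBr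
Why: Lombardo–Takai methylenation with the zinc/titanium methylene reagent should convert the hindered bridging ketone, the only ketone present, into the exocyclic alkene without touching esters or the ketal.

Step 11
Reactants: 20 C18-methylene acetate
Product: 21 C18-methylene C4 alcohol
Conditions: K2CO3, MeOH, 40 °C
Reagents that add atoms: none
Why: Methanolysis should remove the acetate by transesterification, the C1 methyl ester can only exchange degenerately, and retro-aldol is no longer possible now that C18 is an alkene.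

Step 12
Reactants: 21 C18-methylene C4 alcohol
Product: 22 C18-methylene C4 ketone
Conditions: Dess–Martin periodinane, NaHCO3, CH2Cl2, 23 °C
Reagents that add atoms: none
Why: Periodinane oxidation of the hindered secondary alcohol under neutral conditions should give the C4 ketone and merge the C4 epimers.

Step 13
Reactants: 22 C18-methylene C4 ketone
Product: 23 C3 tertiary alcohol (α-ketol; C8 dioxolane)
Conditions: KN(SiMe3)2, THF, −78 °C; then 2-(benzenesulfonyl)-3-phenyloxaziridine, −78 °C; NH4Cl
Reagents that add atoms: 2-(benzenesulfonyl)-3-phenyloxaziridine, O=S(=O)(c1ccccc1)N1OC1c1ccccc1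
Why: The C4 ketone can enolise only toward C3 (C5 is quaternary), and enolate oxidation by the N-sulfonyloxaziridine should occur on the face syn to the one-carbon bridge C18 and away from ring C, which places OH exo as in the target and merges the C3 epimers.

Step 14
Reactants: 23 C3 tertiary alcohol
Product: 24 C8 ketone α-ketol
Conditions: PPTS, acetone/H2O, 60 °C
Reagents that add atoms: water, O
Why: Mild acid hydrolysis of the dioxolane should free the C8 ketone without protonating the hindered electron-poor alkene, and C7, again α to a ketone, should settle in the trans-fused arrangement, the only one that keeps C8 out of the concave face of the bicycle.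

Step 15
Reactants: 24 C8 ketone α-ketol
Product: 25 C3 triethylsilyl ether
Conditions: Et3SiOTf, 2,6-lutidine, CH2Cl2, −78 → 0 °C
Reagents that add atoms: triethylsilyl trifluoromethanesulfonate, CC[Si](CC)(CC)OS(=O)(=O)C(F)(F)F
Why: Silyl triflate with a hindered pyridine base should silylate the tertiary alcohol, which blocks α-ketol rearrangement and alkoxide chemistry during the ring A sequence.

Step 16
Reactants: 25 C3 triethylsilyl ether
Product: 26 C8–C9 trimethylsilyl enol ether
Conditions: LiN(i-Pr)2, Me3SiCl, THF, −78 °C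
Reagents that add atoms: chlorotrimethylsilane, C[Si](C)(C)Cl
Why: Kinetic deprotonation with in situ silyl chloride trapping should take a C9 methylene proton (C7–H is tertiary and flanked by quaternary C17, and the C4 ketone has no α-hydrogen) and give the regiodefined silyl enol ether.

Step 17
Reactants: 26 C8–C9 trimethylsilyl enol ether
Product: 27 C9=C14 enone
Conditions: Pd(OAc)2 (1.1 equiv), MeCN, 23 °C
Reagents that add atoms: none
Why: Saegusa–Ito oxidation, in which palladium diacetate (divalent palladium) forms the oxa-π-allyl complex and β-hydride elimination follows, should give the C9=C14 enone.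

Step 18
Reactants: 27 C9=C14 enone
Product: 28 9-iodo enone
Conditions: I2, pyridine/CH2Cl2, 23 °C
Reagents that add atoms: iodine, II
Why: Pyridine-mediated α-iodination of the enone (conjugate addition of pyridine, iodination of the enolate, elimination) should put iodine on C9.

Step 19
Reactants: 28 9-iodo enone
Product: 29 C8 tertiary allylic alcohol
Conditions: CH3Li, CeCl3, THF, −78 °C; NH4Cl
Reagents that add atoms: methyllithium, [Li]C
Why: The organocerium reagent should add 1,2 to the enone carbonyl without iodine–metal exchange or enolisation, while the C4 ketone between two fully substituted carbons and the bridgehead ester are shielded, the carbinol configuration at C8 being irrelevant.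

Step 20
Reactants: 29 C8 tertiary allylic alcohol
Product: 30 transposed iodo enone (C8(CH3)=C9(I)–C14=O)
Conditions: pyridinium chlorochromate (C5H5NH[CrO3Cl]), NaOAc, 4 Å sieves, CH2Cl2, 23 °C
Reagents that add atoms: pyridinium chlorochromate, [O-][Cr](=O)(=O)Cl.c1cc[nH+]cc1
Why: Dauben–Babler oxidative transposition, in which the tertiary allylic chromate ester undergoes a [3,3] shift to C14 and is oxidised there, should move the carbonyl from C8 to C14 and leave the C8(CH3)=C9 double bond.

Step 21
Reactants: 30 transposed iodo enone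
Product: 31 C9 ethyl acetate enone
Conditions: BrZnCH2CO2Et, Pd[P(t-Bu)3]2 (5 mol %), THF, 23 °C
Reagents that add atoms: (2-ethoxy-2-oxoethyl)zinc bromide, CCOC(=O)C[Zn]Br
Why: Negishi coupling of the zinc ester enolate (Reformatsky reagent) with the alkenyl iodide under zerovalent palladium should attach the acetate arm (C10, C11) to C9, zinc enolates being tolerant of ketones and esters.

Step 22
Reactants: 31 C9 ethyl acetate enone
Product: 32 C14 dienyl triflate
Conditions: LiN(SiMe3)2, THF, −78 °C; then PhNTf2, −78 → 0 °C; NH4Cl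
Reagents that add atoms: N-phenylbis(trifluoromethanesulfonimide), O=S(=O)(N(c1ccccc1)S(=O)(=O)C(F)(F)F)C(F)(F)F
Why: Kinetic deprotonation of the enone at the α′ methylene C15, whose hydrogens are more acidic than those of the ester arm, should give the cross-conjugated dienolate, which is O-sulfonylated to the dienyl triflate with the C14=C15 double bond in place.

Step 23
Reactants: 32 C14 dienyl triflate
Product: 34 C14 acetyl diene, via ethoxyvinyl diene 33 (not isolated)
Conditions: Bu3SnC(OEt)=CH2, Pd(PPh3)4 (5 mol %), LiCl, THF, 65 °C; then 0.5 M HCl, THF, 0 °C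
Reagents that add atoms: tributyl(1-ethoxyvinyl)stannane, CCCC[Sn](CCCC)(CCCC)C(=C)OCC; water, O
Why: Stille coupling of the dienyl triflate with the 1-ethoxyvinyl stannane (an acetyl anion equivalent) followed by brief acid hydrolysis of the enol ether should install the acetyl group on C14.

Step 24
Reactants: 34 C14 acetyl diene
Product: 36 ring A lactone (C3–OSiEt3; C18=CH2), via magnesium alkoxide 35 (not isolated)
Conditions: CH3MgBr, CeCl3, THF, −78 → 23 °C; NH4Cl
Reagents that add atoms: methylmagnesium bromide, C[Mg]Br
Why: 1,2-Addition of the methyl nucleophile to the unhindered methyl ketone should give a tertiary alkoxide that acylates itself on the neighbouring ethyl ester in a six-membered lactonisation, which closes ring A.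

Step 25
Reactants: 36 ring A lactone
Product: 37 hydroxy lactone (C3–OH; C18=CH2)
Conditions: HF·pyridine, pyridine, THF, 0 → 23 °C
Reagents that add atoms: none
Why: Buffered fluoride should cleave the triethylsilyl ether without touching the lactone, the diene or the ketone.

Step 26
Reactants: 37 hydroxy lactone
Product: 38 CNP0605450.1 (target)
Conditions: VO(acac)2 (10 mol %), t-BuOOH, CH2Cl2, 0 → 23 °C
Reagents that add atoms: tert-butyl hydroperoxide, CC(C)(C)OO
Why: In this hydroxyl-directed epoxidation the C3 alkoxide binds the oxovanadium peroxide and, in the boat form of ring D, sits flagpole over C18, so oxygen should be delivered to the exocyclic alkene from the ring D face (the other face is blocked by the axial C17 methyl) while the remote diene, lacking a directing group, reacts far more slowly.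

**Compound list**
1 | cycloheptane-1,3-dione | O=C1CCCCC(=O)C1 | starting material
2 | 3-ethoxycyclohept-2-en-1-one | CCOC1=CC(=O)CCCC1 | intermediate
3 | prop-2-en-1-ylmagnesium bromide | C=CC[Mg]Br | starting material
4 | bromomagnesium 3-ethoxy-1-(prop-2-en-1-yl)cyclohept-2-en-1-olate (racemic) | CCOC1=CC(O[Mg]Br)(CC=C)CCCC1 | intermediate
5 | 3-hydroxy-3-(prop-2-en-1-yl)cycloheptan-1-one (racemic) | C=CCC1(O)CCCCC(=O)C1 | intermediate
6 | 3-(prop-2-en-1-yl)cyclohept-2-en-1-one | C=CCC1=CC(=O)CCCC1 | intermediate
7 | trimethylaluminium | C[Al](C)C | starting material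
8 | methyl 2-(bromomethyl)prop-2-enoate | C=C(CBr)C(=O)OC | starting material
9 | dimethyl{[(3R)-3-methyl-3-(prop-2-en-1-yl)cyclohept-1-en-1-yl]oxy}alumane | C=CC[C@@]1(C)CCCCC(O[Al](C)C)=C1 | intermediate
10 | methyl 2-{[(1R,2R)-2-methyl-7-oxo-2-(prop-2-en-1-yl)cycloheptyl]methyl}prop-2-enoate | COC(=O)C(=C)C[C@H]1C(=O)CCCC[C@]1(C)CC=C | intermediate
11 | dimethylphenylsilyl ketene acetal of 12 | COC(O[Si](C)(C)c1ccccc1)=C(C)C[C@H]1C(=O)CCCC[C@]1(C)CC=C | intermediate
12 | methyl 2-methyl-3-[(1R,2R)-2-methyl-7-oxo-2-(prop-2-en-1-yl)cycloheptyl]propanoate (C5 epimers) | COC(=O)C(C)C[C@H]1C(=O)CCCC[C@]1(C)CC=C | intermediate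
13 | methyl 2-methyl-3-[(6R,7R)-7-methyl-7-(prop-2-en-1-yl)-1,4-dioxaspiro[4.6]undecan-6-yl]propanoate | COC(=O)C(C)C[C@H]1C2(OCCO2)CCCC[C@]1(C)CC=C | intermediate
14 | methyl 3-[(6R,7R)-7-(2-methoxy-2-oxoethyl)-7-methyl-1,4-dioxaspiro[4.6]undecan-6-yl]-2-methylpropanoate | COC(=O)C(C)C[C@H]1C2(OCCO2)CCCC[C@]1(C)CC(=O)OC | intermediate
15 | ring B/C β-keto ester: C1–CO2CH3, C18 ketone, C5–CH3, C17–CH3, C8 dioxolane, C7–H trans to C17–CH3 | COC(=O)C1C(=O)C(C)C[C@H]2C3(OCCO3)CCCC[C@]12C | intermediate
16 | methacrolein (2-methylprop-2-enal) | CC(=C)C=O | starting material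
17 | Michael adduct: 15 with CH2CH(CH3)CHO on C1, anti to the C17 methyl | COC(=O)[C@@]1(CC(C)C=O)C(=O)C(C)C[C@H]2C3(OCCO3)CCCC[C@]12C | intermediate
18 | ring D aldol product: bicyclo[3.3.1]nonane with C4–OH, C3–CH3, C18 ketone, C8 dioxolane | COC(=O)[C@]12CC(C)C(O)[C@](C)(C[C@H]3C4(OCCO4)CCCC[C@@]31C)C2=O | intermediate
19 | C4 acetate of 18 | COC(=O)[C@]12CC(C)C(OC(C)=O)[C@](C)(C[C@H]3C4(OCCO4)CCCC[C@@]31C)C2=O | intermediate
20 | C18-methylene acetate | COC(=O)[C@]12CC(C)C(OC(C)=O)[C@](C)(C[C@H]3C4(OCCO4)CCCC[C@@]31C)C2=C | intermediate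
21 | C18-methylene C4 alcohol | COC(=O)[C@]12CC(C)C(O)[C@](C)(C[C@H]3C4(OCCO4)CCCC[C@@]31C)C2=C | intermediate
22 | C18-methylene C4 ketone | COC(=O)[C@]12CC(C)C(=O)[C@](C)(C[C@H]3C4(OCCO4)CCCC[C@@]31C)C2=C | intermediate
23 | C3 tertiary alcohol (OH exo, α-ketol), C8 dioxolane | COC(=O)[C@]12C[C@@](C)(O)C(=O)[C@](C)(C[C@H]3C4(OCCO4)CCCC[C@@]31C)C2=C | intermediate
24 | C8 ketone α-ketol | COC(=O)[C@]12C[C@@](C)(O)C(=O)[C@](C)(C[C@H]3C(=O)CCCC[C@@]31C)C2=C | intermediate
25 | C3 triethylsilyl ether of 24 | COC(=O)[C@]12C[C@@](C)(O[Si](CC)(CC)CC)C(=O)[C@](C)(C[C@H]3C(=O)CCCC[C@@]31C)C2=C | intermediate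
26 | C8–C9 trimethylsilyl enol ether of 25 | COC(=O)[C@]12C[C@@](C)(O[Si](CC)(CC)CC)C(=O)[C@](C)(C[C@H]3C(O[Si](C)(C)C)=CCCC[C@@]31C)C2=C | intermediate
27 | C9=C14 enone (C8 ketone) | COC(=O)[C@]12C[C@@](C)(O[Si](CC)(CC)CC)C(=O)[C@](C)(C[C@H]3C(=O)C=CCC[C@@]31C)C2=C | intermediate
28 | 9-iodo enone | COC(=O)[C@]12C[C@@](C)(O[Si](CC)(CC)CC)C(=O)[C@](C)(C[C@H]3C(=O)C(I)=CCC[C@@]31C)C2=C | intermediate
29 | C8 tertiary allylic alcohol (C8–CH3, C8–OH, C9–I) | COC(=O)[C@]12C[C@@](C)(O[Si](CC)(CC)CC)C(=O)[C@](C)(C[C@H]3C(C)(O)C(I)=CCC[C@@]31C)C2=C | intermediate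
30 | transposed iodo enone: C8(CH3)=C9(I)–C14=O | COC(=O)[C@]12C[C@@](C)(O[Si](CC)(CC)CC)C(=O)[C@](C)(C[C@H]3C(C)=C(I)C(=O)CC[C@@]31C)C2=C | intermediate
31 | C9 ethyl acetate enone: C9–CH2CO2Et, C14 ketone | COC(=O)[C@]12C[C@@](C)(O[Si](CC)(CC)CC)C(=O)[C@](C)(C[C@H]3C(C)=C(CC(=O)OCC)C(=O)CC[C@@]31C)C2=C | intermediate
32 | C14 dienyl triflate | COC(=O)[C@]12C[C@@](C)(O[Si](CC)(CC)CC)C(=O)[C@](C)(C[C@H]3C(C)=C(CC(=O)OCC)C(OS(=O)(=O)C(F)(F)F)=CC[C@@]31C)C2=C | intermediate
33 | C14 1-ethoxyvinyl diene | COC(=O)[C@]12C[C@@](C)(O[Si](CC)(CC)CC)C(=O)[C@](C)(C[C@H]3C(C)=C(CC(=O)OCC)C(C(=C)OCC)=CC[C@@]31C)C2=C | intermediate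
34 | C14 acetyl diene | COC(=O)[C@]12C[C@@](C)(O[Si](CC)(CC)CC)C(=O)[C@](C)(C[C@H]3C(C)=C(CC(=O)OCC)C(C(C)=O)=CC[C@@]31C)C2=C | intermediate
35 | bromomagnesium C13 tertiary alkoxide | COC(=O)[C@]12C[C@@](C)(O[Si](CC)(CC)CC)C(=O)[C@](C)(C[C@H]3C(C)=C(CC(=O)OCC)C(C(C)(C)O[Mg]Br)=CC[C@@]31C)C2=C | intermediate
36 | ring A lactone with C3–OSiEt3 and C18=CH2 | COC(=O)[C@]12C[C@@](C)(O[Si](CC)(CC)CC)C(=O)[C@](C)(C[C@H]3C(C)=C4CC(=O)OC(C)(C)C4=CC[C@@]31C)C2=C | intermediate
37 | hydroxy lactone with C3–OH and C18=CH2 | COC(=O)[C@]12C[C@@](C)(O)C(=O)[C@](C)(C[C@H]3C(C)=C4CC(=O)OC(C)(C)C4=CC[C@@]31C)C2=C | intermediate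
38 | CNP0605450.1 | COC(=O)[C@]12C[C@@](C)(O)C(=O)[C@](C)(C[C@H]3C(C)=C4CC(=O)OC(C)(C)C4=CC[C@@]31C)[C@]21CO1 | target

Total step count: 26. Longest linear sequence: 26 steps (1 to 38).

**Steps most likely to fail**

Step 3 (key step). The aluminium enolate may alkylate too slowly at the hindered C7, bromide 8 may be consumed by residual methyl–metal species, or the electrophile may discriminate poorly between the methyl and allyl groups on C17. The fallback sets out from 6 and returns at 10. The conjugate addition is run as in step 3, but enolate 9 is O-silylated with Me3SiOTf and the trimethylsilyl enol ether F1 is isolated, which stores the enolate regiochemistry. CH3Li in THF then releases the lithium enolate F2, which is alkylated with 8 in THF/DMPU at −78 °C to give 10. The C7 epimers are equilibrated with DBU as before.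

Step 8. Under amine base the C18 ketone may enolise toward the methyl-bearing C5 too slowly, so that retro-Michael cleavage and self-condensation of the aldehyde overtake ring closure. The fallback sets out from 15 and returns at 18. The Michael addition alone is run with catalytic Et3N at 0 °C and Michael adduct 17 is isolated. The aldol closure is then done under acid (aqueous HCl in THF, 50 °C), where the ketone enol adds to the protonated aldehyde. This also hydrolyses the dioxolane and gives hydroxy diketone F3. Its C8 ketone is re-protected selectively with (Me3SiOCH2)2 and catalytic Me3SiOTf, the C18 ketone between two quaternary carbons being inert to ketalisation, which gives 18.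

Step 26. Chemoselectivity may be lost: the hindered, electron-poor exocyclic alkene may be oxidised more slowly than the electron-rich C8=C9–C14=C15 diene, or the α-ketol may be degraded by the vanadium peroxide. The fallback sets out from 31 and returns at 38. The epoxide is installed before the diene exists, at enone 31, where the only other alkene is deactivated by conjugation. mCPBA with NaHCO3 in CH2Cl2 should attack C18=CH2 from the open ring D face and give spiro-epoxide F4. This hindered neopentyl-type oxirane is then carried through the same operations: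
- LiN(SiMe3)2 and PhNTf2 give dienyl triflate F5.
- Stille coupling with Bu3SnC(OEt)=CH2 (Pd(PPh3)4, CuI, CsF, DMF, in place of LiCl) gives ethoxyvinyl diene F6, and hydrolysis with oxalic acid on wet silica gives methyl ketone F7.
- CH3MgBr with CeCl3 at −78 °C gives magnesium alkoxide F8, which on warming closes to epoxy lactone F9.
- Bu4NF buffered with AcOH removes the silyl group and gives 38.

Further compounds
F1 | step 3 | trimethyl{[(3R)-3-methyl-3-(prop-2-en-1-yl)cyclohept-1-en-1-yl]oxy}silane | C=CC[C@@]1(C)CCCCC(O[Si](C)(C)C)=C1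
F2 | step 3 | lithium (3R)-3-methyl-3-(prop-2-en-1-yl)cyclohept-1-en-1-olate | C=CC[C@@]1(C)CCCCC(O[Li])=C1
F3 | step 8 | hydroxy diketone (18 with a free C8 ketone) | COC(=O)[C@]12CC(C)C(O)[C@](C)(C[C@H]3C(=O)CCCC[C@@]31C)C2=O
F4 | step 26 | C18 spiro-epoxide of 31 | COC(=O)[C@]12C[C@@](C)(O[Si](CC)(CC)CC)C(=O)[C@](C)(C[C@H]3C(C)=C(CC(=O)OCC)C(=O)CC[C@@]31C)[C@]21CO1
F5 | step 26 | epoxy dienyl triflate | COC(=O)[C@]12C[C@@](C)(O[Si](CC)(CC)CC)C(=O)[C@](C)(C[C@H]3C(C)=C(CC(=O)OCC)C(OS(=O)(=O)C(F)(F)F)=CC[C@@]31C)[C@]21CO1
F6 | step 26 | epoxy 1-ethoxyvinyl diene | COC(=O)[C@]12C[C@@](C)(O[Si](CC)(CC)CC)C(=O)[C@](C)(C[C@H]3C(C)=C(CC(=O)OCC)C(C(=C)OCC)=CC[C@@]31C)[C@]21CO1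
F7 | step 26 | epoxy C14 acetyl diene | COC(=O)[C@]12C[C@@](C)(O[Si](CC)(CC)CC)C(=O)[C@](C)(C[C@H]3C(C)=C(CC(=O)OCC)C(C(C)=O)=CC[C@@]31C)[C@]21CO1
F8 | step 26 | epoxy bromomagnesium C13 alkoxide | COC(=O)[C@]12C[C@@](C)(O[Si](CC)(CC)CC)C(=O)[C@](C)(C[C@H]3C(C)=C(CC(=O)OCC)C(C(C)(C)O[Mg]Br)=CC[C@@]31C)[C@]21CO1
F9 | step 26 | epoxy lactone with C3–OSiEt3 | COC(=O)[C@]12C[C@@](C)(O[Si](CC)(CC)CC)C(=O)[C@](C)(C[C@H]3C(C)=C4CC(=O)OC(C)(C)C4=CC[C@@]31C)[C@]21CO1
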